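**Retrosynthetic overview**
- The route rests on C6 of ring A: it is the only carbon-substituted position of ring A and lies between the oxygen-bearing C5 and C7. On a phloroglucinol-derived ring, substitution or pyranone closure cannot tell C6 from C8.
- Ring A is therefore made last from open-chain atoms. After removal of the allyl and silyl groups it is cut at C5–C6, C7–C8 and C4a–C5 into a 6-aryl-4-pyranon-2-yl diazomethyl ketone (a ketene precursor) and a triisopropylsilyl ynol ether carrying the finished (1S,3S)-cyclohexylmethyl unit.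
- The diazoketone comes from 3,4-dihydroxyacetophenone by allylation, two Claisen condensations (ethyl acetate, diethyl oxalate), pyranone closure, hydrolysis and diazomethane.
- The ynol ether comes from 4,4-dimethylcyclohex-2-enone by iodination, CBS reduction (carbinol centre), silylation, hydroxymethylation, Johnson–Claisen rearrangement (second centre and exocyclic methylene) and Kowalski homologation.
- Ring order: ring B and the carbocycle are bought, ring C (the pyranone) is closed in step 3, ring A in step 12.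

Key step: step 12

Remark (assumption): the target descriptors are read as (S) at the carbinol carbon and (S) at the ring carbon bearing the benzylic CH2, so that hydroxyl and arylmethyl are trans across the methylidene carbon. Flavone numbering (O1, C2 … C8a) is used for the chromenone.

**Route**

Step 1
Reactants: 1 1-(3,4-dihydroxyphenyl)ethan-1-one
Product: 2 1-[3,4-bis(prop-2-en-1-yloxy)phenyl]ethan-1-one
Conditions: allyl bromide, K2CO3, DMF, 60 °C
Reagents that add atoms: allyl bromide, C=CCBr
Why: Williamson ether synthesis; carbonate deprotonates both phenols, which displace bromide, and the ketone is not enolised under these conditions.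

Step 2
Reactants: 2 1-[3,4-bis(prop-2-en-1-yloxy)phenyl]ethan-1-one; 3 ethyl acetate
Product: 4 1-[3,4-bis(prop-2-en-1-yloxy)phenyl]butane-1,3-dione
Conditions: NaH, THF, 0 °C → reflux; then aq. HCl
Reagents that add atoms: none
Why: Crossed Claisen condensation; the sodium enolate of 2 is acylated by ethyl acetate and the equilibrium is pulled through by deprotonation of the 1,3-diketone, the allyl aryl ethers being inert to NaH.

Step 3
Reactants: 4 1-[3,4-bis(prop-2-en-1-yloxy)phenyl]butane-1,3-dione; 5 diethyl oxalate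
Product: 7 ethyl 6-[3,4-bis(prop-2-en-1-yloxy)phenyl]-4-oxo-4H-pyran-2-carboxylate, via triketo ester 6 (not isolated)
Conditions: NaOEt, EtOH, 0 → 25 °C; then conc. HCl, EtOH, reflux
Reagents that add atoms: none
Why: A second Claisen condensation at the terminal methyl group under equilibrating ethoxide (the doubly enolised triketo ester is the thermodynamic sink) followed by acid-catalysed cyclodehydration of the 1,3,5-tricarbonyl unit closes ring C, the classical route to 6-aryl-4-pyranone-2-carboxylates.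

Step 4
Reactants: 7 ethyl 6-[3,4-bis(prop-2-en-1-yloxy)phenyl]-4-oxo-4H-pyran-2-carboxylate
Product: 8 6-[3,4-bis(prop-2-en-1-yloxy)phenyl]-4-oxo-4H-pyran-2-carboxylic acid
Conditions: LiOH (1.1 equiv), THF/H2O, 0 °C; then aq. HCl to pH 2
Reagents that add atoms: lithium hydroxide in water, [Li+].[OH-]
Why: Saponification of an activated heteroaryl ester with one equivalent of hydroxide at 0 °C; should hydroxide open the pyranone, the acidic work-up recloses the tricarbonyl form.

Step 5
Reactants: 8 6-[3,4-bis(prop-2-en-1-yloxy)phenyl]-4-oxo-4H-pyran-2-carboxylic acid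
Product: 10 2-diazo-1-{6-[3,4-bis(prop-2-en-1-yloxy)phenyl]-4-oxo-4H-pyran-2-yl}ethan-1-one, via acid chloride 9 (not isolated)
Conditions: (COCl)2, DMF (cat.), CH2Cl2, 0 → 25 °C; then CH2N2 (2.5 equiv), Et2O, 0 °C
Reagents that add atoms: diazomethane, C=[N+]=[N-]; oxalyl chloride, O=C(Cl)C(=O)Cl (chlorine of intermediate 9 only)
Why: Acylation of diazomethane by an acid chloride (the first stage of an Arndt–Eistert sequence), a second equivalent of diazomethane taking up the HCl; the unactivated allyl alkenes do not react with diazomethane at 0 °C.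

Step 6
Reactants: 11 4,4-dimethylcyclohex-2-en-1-one
Product: 12 2-iodo-4,4-dimethylcyclohex-2-en-1-one
Conditions: I2, pyridine, CH2Cl2, 0 → 25 °C
Reagents that add atoms: iodine, II
Why: α-Iodination of an enone by I2/pyridine (conjugate addition of pyridine, iodination of the enolate, loss of pyridine), which tolerates the quaternary γ-carbon.

Step 7
Reactants: 12 2-iodo-4,4-dimethylcyclohex-2-en-1-one
Product: 13 (1S)-2-iodo-4,4-dimethylcyclohex-2-en-1-ol
Conditions: (R)-2-methyl-CBS-oxazaborolidine [(3aR)-1-methyl-3,3-diphenyltetrahydro-1H,3H-pyrrolo[1,2-c][1,3,2]oxazaborole] (0.2 equiv), BH3·SMe2, THF, −20 °C; MeOH quench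
Reagents that add atoms: none
Why: Corey–Bakshi–Shibata reduction; the iodoalkenyl carbon acts as the large ketone substituent, so the (R)-catalyst should deliver hydride to the face that gives the (S)-carbinol, which becomes the hydroxyl-bearing stereocentre of the target.

Step 8
Reactants: 13 (1S)-2-iodo-4,4-dimethylcyclohex-2-en-1-ol
Product: 14 tert-butyl{[(1S)-2-iodo-4,4-dimethylcyclohex-2-en-1-yl]oxy}dimethylsilane
Conditions: TBSCl, imidazole, DMF, 25 °C
Reagents that add atoms: tert-butyldimethylsilyl chloride, CC(C)(C)[Si](C)(C)Cl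
Why: Standard imidazole-promoted silylation of a secondary allylic alcohol; the ether survives the organolithium, Claisen and Kowalski conditions ahead.

Step 9
Reactants: 14 tert-butyl{[(1S)-2-iodo-4,4-dimethylcyclohex-2-en-1-yl]oxy}dimethylsilane
Product: 17 [(6S)-6-(tert-butyldimethylsilyloxy)-3,3-dimethylcyclohex-1-en-1-yl]methanol, via vinyllithium 15 (not isolated), via enal 16 (not isolated)
Conditions: t-BuLi (2.1 equiv), Et2O, −78 °C; DMF, −78 → 0 °C; then MeOH, NaBH4, 0 °C
Reagents that add atoms: N,N-dimethylformamide, CN(C)C=O; tert-butyllithium, [Li]C(C)(C)C (lithium of intermediate 15 only)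
Why: Iodine–lithium exchange at −78 °C gives the vinyllithium, which is formylated by DMF before oxygen-to-carbon silyl migration can compete, and NaBH4 reduces the enal at the carbonyl to the primary allylic alcohol without touching the carbinol stereocentre.

Step 10
Reactants: 17 [(6S)-6-(tert-butyldimethylsilyloxy)-3,3-dimethylcyclohex-1-en-1-yl]methanol; 18 triethyl orthoacetate
Product: 20 ethyl 2-[(1S,3S)-3-(tert-butyldimethylsilyloxy)-6,6-dimethyl-2-methylidenecyclohexyl]acetate, via ketene acetal 19 (not isolated)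
Conditions: EtCO2H (cat.), xylene, 140 °C, EtOH distilled off
Reagents that add atoms: none
Why: Johnson–Claisen rearrangement; alcohol exchange gives the mixed ketene acetal 19, whose chair-like [3,3] shift forms the C–C bond at the ring alkene carbon next to CMe2 and moves the double bond to the exocyclic position, and the new stereocentre is set by the (S)-carbinol carbon because the ketene acetal arm should reach the ring only on the face away from the neighbouring OTBS group (pseudoaxial to avoid allylic strain with the CH2O arm), giving the trans (1S,3S) isomer.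

Step 11
Reactants: 20 ethyl 2-[(1S,3S)-3-(tert-butyldimethylsilyloxy)-6,6-dimethyl-2-methylidenecyclohexyl]acetate
Product: 23 tert-butyl{[(1S,3S)-4,4-dimethyl-2-methylidene-3-{3-[tri(propan-2-yl)silyloxy]prop-2-yn-1-yl}cyclohexyl]oxy}dimethylsilane, via dibromoketone enolate 21 (not isolated), via lithium ynolate 22 (not isolated)
Conditions: CH2Br2, lithium 2,2,6,6-tetramethylpiperidide, THF, −78 °C; 20; lithium hexamethyldisilazide; n-BuLi, −78 → 25 °C; TIPSCl, −78 → 0 °C
Reagents that add atoms: dibromomethane, BrCBr; triisopropylsilyl chloride, CC(C)[Si](Cl)(C(C)C)C(C)C (the lithium of intermediates 21 and 22 comes from lithium hexamethyldisilazide and n-butyllithium, CCCC[Li])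
Why: Kowalski ester homologation; LiCHBr2 adds to the ester, the dibromoketone enolate undergoes bromine–lithium exchange and 1,2-shift of the alkyl group to the ynolate, and the bulky TIPSCl silylates the ynolate on oxygen to give the ynol ether, neither stereocentre being involved.

Step 12
Reactants: 10 2-diazo-1-{6-[3,4-bis(prop-2-en-1-yloxy)phenyl]-4-oxo-4H-pyran-2-yl}ethan-1-one; 23 tert-butyl{[(1S,3S)-4,4-dimethyl-2-methylidene-3-{3-[tri(propan-2-yl)silyloxy]prop-2-yn-1-yl}cyclohexyl]oxy}dimethylsilane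
Product: 27 2-[3,4-bis(prop-2-en-1-yloxy)phenyl]-6-{[(1S,3S)-3-(tert-butyldimethylsilyloxy)-6,6-dimethyl-2-methylidenecyclohexyl]methyl}-5-hydroxy-7-[tri(propan-2-yl)silyloxy]-4H-chromen-4-one, via pyranonylketene 24 (not isolated), via cyclobutenone 25 (not isolated), via dienylketene 26 (not isolated)
Conditions: hν (365 nm), degassed ClCH2CH2Cl, 25 °C; then 80 °C in the dark
Reagents that add atoms: none
Why: Proposed new method: irradiation expels N2 from 10 and the pyranon-2-yl group shifts to the carbene carbon (Wolff rearrangement, which also makes the C8–C8a bond) to give ketene 24; the nucleophilic, alkyl-bearing carbon of ynol ether 23 attacks the ketene carbon and a [2+2] cycloaddition gives cyclobutenone 25 (bonds C5–C6 and C7–C8). Four-electron electrocyclic opening of 25 gives dienylketene 26, and ring A closes by thermal six-electron disrotatory electrocyclisation of 26 between the ketene carbon and pyranone C3 (bond C4a–C5), after which the C4a hydrogen, flanked by two carbonyl groups, moves to oxygen to give the C5 phenol. The closest known reaction type is the Danheiser benzannulation in its photochemical Wolff form, run with aryl and five-membered heteroaryl diazomethyl ketones and siloxyalkynes but not with a 4-pyranone; the pyranone C2=C3 bond is much less aromatic than a benzene bond, so the closure should cost less than in the aryl cases. No stereocentre is created (the sp3 carbons of 25 and of the cyclohexadienone are transient), and the two existing ones are not reacting atoms and carry no acidic hydrogen. Only regiochemistry is needed: the ynol ether is polarised so that its alkyl carbon bonds to the ketene carbon, which puts the chain on C6 between O5 (the ketene oxygen) and O7 (the ynol oxygen), while O1 was fixed in the pyranone before ring A existed, so a C8 isomer cannot arise. The medium is neutral and aprotic, so the silyl ethers, the allyl ethers and the exocyclic alkene should pass unchanged, and light near 365 nm is chosen to excite the diazoketone while sparing the pyranone and flavone chromophores as far as possible.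

Step 13
Reactants: 27 2-[3,4-bis(prop-2-en-1-yloxy)phenyl]-6-{[(1S,3S)-3-(tert-butyldimethylsilyloxy)-6,6-dimethyl-2-methylidenecyclohexyl]methyl}-5-hydroxy-7-[tri(propan-2-yl)silyloxy]-4H-chromen-4-one
Product: 28 2-[3,4-bis(prop-2-en-1-yloxy)phenyl]-5,7-dihydroxy-6-{[(1S,3S)-3-hydroxy-6,6-dimethyl-2-methylidenecyclohexyl]methyl}-4H-chromen-4-one
Conditions: Bu4NF (3 equiv), THF, 0 → 25 °C; aq. NH4Cl work-up
Reagents that add atoms: none
Why: Fluoride cleaves the aryl triisopropylsilyl ether and the secondary TBS ether; no acid is used, so the C7 phenol cannot add to the exocyclic alkene, and the catechol is still masked while the medium is basic.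

Step 14
Reactants: 28 2-[3,4-bis(prop-2-en-1-yloxy)phenyl]-5,7-dihydroxy-6-{[(1S,3S)-3-hydroxy-6,6-dimethyl-2-methylidenecyclohexyl]methyl}-4H-chromen-4-one
Product: 29 2-(3,4-dihydroxyphenyl)-5,7-dihydroxy-6-{[(1S,3S)-3-hydroxy-6,6-dimethyl-2-methylidenecyclohexyl]methyl}-4H-chromen-4-one
Conditions: Pd(PPh3)4 (zerovalent palladium, 5 mol %), morpholine, THF, 25 °C, under argon
Reagents that add atoms: none
Why: Tsuji–Trost deallylation; Pd(PPh3)4 inserts into the allyl aryl ethers and morpholine captures the allyl groups, while the free allylic alcohol is not ionised under these neutral conditions.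

**Compound list**
1 | 1-(3,4-dihydroxyphenyl)ethan-1-one | CC(=O)c1ccc(O)c(O)c1 | starting material
2 | 1-[3,4-bis(prop-2-en-1-yloxy)phenyl]ethan-1-one | CC(=O)c1ccc(OCC=C)c(OCC=C)c1 | intermediate
3 | ethyl acetate | CCOC(C)=O | starting material
4 | 1-[3,4-bis(prop-2-en-1-yloxy)phenyl]butane-1,3-dione | CC(=O)CC(=O)c1ccc(OCC=C)c(OCC=C)c1 | intermediate
5 | diethyl oxalate | CCOC(=O)C(=O)OCC | starting material
6 | ethyl 6-[3,4-bis(prop-2-en-1-yloxy)phenyl]-2,4,6-trioxohexanoate | CCOC(=O)C(=O)CC(=O)CC(=O)c1ccc(OCC=C)c(OCC=C)c1 | intermediate (not isolated)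
7 | ethyl 6-[3,4-bis(prop-2-en-1-yloxy)phenyl]-4-oxo-4H-pyran-2-carboxylate | CCOC(=O)c1cc(=O)cc(-c2ccc(OCC=C)c(OCC=C)c2)o1 | intermediate
8 | 6-[3,4-bis(prop-2-en-1-yloxy)phenyl]-4-oxo-4H-pyran-2-carboxylic acid | OC(=O)c1cc(=O)cc(-c2ccc(OCC=C)c(OCC=C)c2)o1 | intermediate
9 | 6-[3,4-bis(prop-2-en-1-yloxy)phenyl]-4-oxo-4H-pyran-2-carbonyl chloride | ClC(=O)c1cc(=O)cc(-c2ccc(OCC=C)c(OCC=C)c2)o1 | intermediate (not isolated)
10 | 2-diazo-1-{6-[3,4-bis(prop-2-en-1-yloxy)phenyl]-4-oxo-4H-pyran-2-yl}ethan-1-one | [N-]=[N+]=CC(=O)c1cc(=O)cc(-c2ccc(OCC=C)c(OCC=C)c2)o1 | intermediate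
11 | 4,4-dimethylcyclohex-2-en-1-one | CC1(C)CCC(=O)C=C1 | starting material
12 | 2-iodo-4,4-dimethylcyclohex-2-en-1-one | CC1(C)CCC(=O)C(I)=C1 | intermediate
13 | (1S)-2-iodo-4,4-dimethylcyclohex-2-en-1-ol | IC1=CC(C)(C)CC[C@@H]1O | intermediate
14 | tert-butyl{[(1S)-2-iodo-4,4-dimethylcyclohex-2-en-1-yl]oxy}dimethylsilane | IC1=CC(C)(C)CC[C@@H]1O[Si](C)(C)C(C)(C)C | intermediate
15 | [(6S)-6-(tert-butyldimethylsilyloxy)-3,3-dimethylcyclohex-1-en-1-yl]lithium | [Li]C1=CC(C)(C)CC[C@@H]1O[Si](C)(C)C(C)(C)C | intermediate (not isolated)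
16 | (6S)-6-(tert-butyldimethylsilyloxy)-3,3-dimethylcyclohex-1-ene-1-carbaldehyde | O=CC1=CC(C)(C)CC[C@@H]1O[Si](C)(C)C(C)(C)C | intermediate (not isolated)
17 | [(6S)-6-(tert-butyldimethylsilyloxy)-3,3-dimethylcyclohex-1-en-1-yl]methanol | OCC1=CC(C)(C)CC[C@@H]1O[Si](C)(C)C(C)(C)C | intermediate
18 | triethyl orthoacetate | CCOC(C)(OCC)OCC | starting material
19 | tert-butyl{[(1S)-2-{[(1-ethoxyethenyl)oxy]methyl}-4,4-dimethylcyclohex-2-en-1-yl]oxy}dimethylsilane | C=C(OCC)OCC1=CC(C)(C)CC[C@@H]1O[Si](C)(C)C(C)(C)C | intermediate (not isolated)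
20 | ethyl 2-[(1S,3S)-3-(tert-butyldimethylsilyloxy)-6,6-dimethyl-2-methylidenecyclohexyl]acetate | C=C1[C@@H](CC(=O)OCC)C(C)(C)CC[C@@H]1O[Si](C)(C)C(C)(C)C | intermediate
21 | lithium enolate of 1,1-dibromo-3-[(1S,3S)-3-(tert-butyldimethylsilyloxy)-6,6-dimethyl-2-methylidenecyclohexyl]propan-2-one | C=C1[C@@H](CC([O-])=C(Br)Br)C(C)(C)CC[C@@H]1O[Si](C)(C)C(C)(C)C.[Li+] | intermediate (not isolated)
22 | lithium 3-[(1S,3S)-3-(tert-butyldimethylsilyloxy)-6,6-dimethyl-2-methylidenecyclohexyl]prop-1-yn-1-olate | C=C1[C@@H](CC#C[O-])C(C)(C)CC[C@@H]1O[Si](C)(C)C(C)(C)C.[Li+] | intermediate (not isolated)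
23 | tert-butyl{[(1S,3S)-4,4-dimethyl-2-methylidene-3-{3-[tri(propan-2-yl)silyloxy]prop-2-yn-1-yl}cyclohexyl]oxy}dimethylsilane | C=C1[C@@H](CC#CO[Si](C(C)C)(C(C)C)C(C)C)C(C)(C)CC[C@@H]1O[Si](C)(C)C(C)(C)C | intermediate
24 | 2-{6-[3,4-bis(prop-2-en-1-yloxy)phenyl]-4-oxo-4H-pyran-2-yl}ethen-1-one (pyranonylketene) | O=C=Cc1cc(=O)cc(-c2ccc(OCC=C)c(OCC=C)c2)o1 | intermediate (not isolated)
25 | 4-{6-[3,4-bis(prop-2-en-1-yloxy)phenyl]-4-oxo-4H-pyran-2-yl}-2-{[(1S,3S)-3-(tert-butyldimethylsilyloxy)-6,6-dimethyl-2-methylidenecyclohexyl]methyl}-3-[tri(propan-2-yl)silyloxy]cyclobut-2-en-1-one (both epimers at the ring CH) | C=C1[C@@H](CC2=C(O[Si](C(C)C)(C(C)C)C(C)C)C(c3cc(=O)cc(-c4ccc(OCC=C)c(OCC=C)c4)o3)C2=O)C(C)(C)CC[C@@H]1O[Si](C)(C)C(C)(C)C | intermediate (not isolated)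
26 | 4-{6-[3,4-bis(prop-2-en-1-yloxy)phenyl]-4-oxo-4H-pyran-2-yl}-2-{[(1S,3S)-3-(tert-butyldimethylsilyloxy)-6,6-dimethyl-2-methylidenecyclohexyl]methyl}-3-[tri(propan-2-yl)silyloxy]buta-1,3-dien-1-one (dienylketene) | C=C1[C@@H](CC(=C=O)C(O[Si](C(C)C)(C(C)C)C(C)C)=Cc2cc(=O)cc(-c3ccc(OCC=C)c(OCC=C)c3)o2)C(C)(C)CC[C@@H]1O[Si](C)(C)C(C)(C)C | intermediate (not isolated)
27 | 2-[3,4-bis(prop-2-en-1-yloxy)phenyl]-6-{[(1S,3S)-3-(tert-butyldimethylsilyloxy)-6,6-dimethyl-2-methylidenecyclohexyl]methyl}-5-hydroxy-7-[tri(propan-2-yl)silyloxy]-4H-chromen-4-one | C=C1[C@@H](Cc2c(O[Si](C(C)C)(C(C)C)C(C)C)cc3oc(-c4ccc(OCC=C)c(OCC=C)c4)cc(=O)c3c2O)C(C)(C)CC[C@@H]1O[Si](C)(C)C(C)(C)C | intermediate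
28 | 2-[3,4-bis(prop-2-en-1-yloxy)phenyl]-5,7-dihydroxy-6-{[(1S,3S)-3-hydroxy-6,6-dimethyl-2-methylidenecyclohexyl]methyl}-4H-chromen-4-one | C=C1[C@@H](Cc2c(O)cc3oc(-c4ccc(OCC=C)c(OCC=C)c4)cc(=O)c3c2O)C(C)(C)CC[C@@H]1O | intermediate
29 | 2-(3,4-dihydroxyphenyl)-5,7-dihydroxy-6-{[(1S,3S)-3-hydroxy-6,6-dimethyl-2-methylidenecyclohexyl]methyl}-4H-chromen-4-one | C=C1[C@@H](Cc2c(O)cc3oc(-c4ccc(O)c(O)c4)cc(=O)c3c2O)C(C)(C)CC[C@@H]1O | target

**Summary**
Total step count: 14. Longest linear sequence: 9 steps (steps 6 to 14, from 4,4-dimethylcyclohex-2-en-1-one).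

**Steps most likely to fail**

Step 12 (Proposed new method). The risks are photodecomposition of the pyranone or of the flavone product under the light needed for the Wolff shift, carbene reactions that outrun the shift, shading of the diazoketone by the strongly absorbing product, and failure of the dienylketene to close onto pyranone C3. The fallback uses known chemistry and fixes C6 by directed iodination and cross-coupling instead of ring construction; it sets out from ester 20 and comes back to the route at target 29. Ester 20 would be saponified (LiOH, THF/MeOH/H2O) to 2-[(1S,3S)-3-(tert-butyldimethylsilyloxy)-6,6-dimethyl-2-methylidenecyclohexyl]acetic acid F1 and condensed with N-hydroxyphthalimide (N,N'-diisopropylcarbodiimide, DMAP, CH2Cl2) to the 1,3-dioxoisoindolin-2-yl ester F2. Commercial luteolin F3 would be silylated on O7, O3' and O4' (TBSCl, imidazole, DMF; the chelated 5-OH stays free) to the tris(silyl) ether F4. F4 would be iodinated ortho to the free 5-OH with I2 and TlOAc (monovalent thallium) in CH2Cl2, the known C6-selective iodination of 5-hydroxy-7-alkoxyflavones, to give the 6-iodoflavone F5. Decarboxylative cross-electrophile coupling of F2 with F5 (NiBr2·MeOCH2CH2OMe, 4,4'-di-tert-butyl-2,2'-bipyridine, Zn, N,N-dimethylacetamide) should give the 6-alkylflavone tetrakis(silyl) ether F6. Bu4NF in THF would then remove all four silyl groups to give 29.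

Step 10. The risks are attack of the ketene acetal on both faces of the ring alkene (poor facial selectivity relative to the OTBS-bearing carbon) and a sluggish shift at the alkene carbon next to CMe2.

Step 11. The risks are enolisation of the ester in place of addition of LiCHBr2, an incomplete 1,2-shift of the carbenoid, silylation of the ynolate on carbon to a silylketene, and hydrolysis of the ynol ether during isolation. The fallback makes the ynolate by oxidising an acetylide; it sets out from ester 20 and comes back at ynol ether 23. Reduction of 20 with i-Bu2AlH (CH2Cl2, −78 °C) would give 2-[(1S,3S)-3-(tert-butyldimethylsilyloxy)-6,6-dimethyl-2-methylidenecyclohexyl]acetaldehyde F7. Homologation of F7 with dimethyl (1-diazo-2-oxopropyl)phosphonate (K2CO3, MeOH; Ohira–Bestmann) would give tert-butyl{[(1S,3S)-4,4-dimethyl-2-methylidene-3-(prop-2-yn-1-yl)cyclohexyl]oxy}dimethylsilane F8. Deprotonation of F8 with n-BuLi and oxidation of the acetylide with lithium tert-butyl peroxide (from t-BuOOH and lithium hexamethyldisilazide, THF, −78 → 0 °C) gives ynolate 22, which is silylated on oxygen with triisopropylsilyl triflate to give 23.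

**Further compounds**
F1 | step 12 | 2-[(1S,3S)-3-(tert-butyldimethylsilyloxy)-6,6-dimethyl-2-methylidenecyclohexyl]acetic acid | C=C1[C@@H](CC(=O)O)C(C)(C)CC[C@@H]1O[Si](C)(C)C(C)(C)C
F2 | step 12 | 1,3-dioxoisoindolin-2-yl 2-[(1S,3S)-3-(tert-butyldimethylsilyloxy)-6,6-dimethyl-2-methylidenecyclohexyl]acetate | C=C1[C@@H](CC(=O)ON2C(=O)c3ccccc3C2=O)C(C)(C)CC[C@@H]1O[Si](C)(C)C(C)(C)C
F3 | step 12 | luteolin (commercial), 2-(3,4-dihydroxyphenyl)-5,7-dihydroxy-4H-chromen-4-one | O=c1cc(-c2ccc(O)c(O)c2)oc2cc(O)cc(O)c12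
F4 | step 12 | 2-[3,4-bis(tert-butyldimethylsilyloxy)phenyl]-7-(tert-butyldimethylsilyloxy)-5-hydroxy-4H-chromen-4-one | O=c1cc(-c2ccc(O[Si](C)(C)C(C)(C)C)c(O[Si](C)(C)C(C)(C)C)c2)oc2cc(O[Si](C)(C)C(C)(C)C)cc(O)c12
F5 | step 12 | 2-[3,4-bis(tert-butyldimethylsilyloxy)phenyl]-7-(tert-butyldimethylsilyloxy)-5-hydroxy-6-iodo-4H-chromen-4-one | O=c1cc(-c2ccc(O[Si](C)(C)C(C)(C)C)c(O[Si](C)(C)C(C)(C)C)c2)oc2cc(O[Si](C)(C)C(C)(C)C)c(I)c(O)c12
F6 | step 12 | 2-[3,4-bis(tert-butyldimethylsilyloxy)phenyl]-7-(tert-butyldimethylsilyloxy)-6-{[(1S,3S)-3-(tert-butyldimethylsilyloxy)-6,6-dimethyl-2-methylidenecyclohexyl]methyl}-5-hydroxy-4H-chromen-4-one | C=C1[C@@H](Cc2c(O[Si](C)(C)C(C)(C)C)cc3oc(-c4ccc(O[Si](C)(C)C(C)(C)C)c(O[Si](C)(C)C(C)(C)C)c4)cc(=O)c3c2O)C(C)(C)CC[C@@H]1O[Si](C)(C)C(C)(C)C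
F7 | step 11 | 2-[(1S,3S)-3-(tert-butyldimethylsilyloxy)-6,6-dimethyl-2-methylidenecyclohexyl]acetaldehyde | C=C1[C@@H](CC=O)C(C)(C)CC[C@@H]1O[Si](C)(C)C(C)(C)C
F8 | step 11 | tert-butyl{[(1S,3S)-4,4-dimethyl-2-methylidene-3-(prop-2-yn-1-yl)cyclohexyl]oxy}dimethylsilane | C=C1[C@@H](CC#C)C(C)(C)CC[C@@H]1O[Si](C)(C)C(C)(C)C
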